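**Plan**
- Retrosynthetic cuts: first the two galloyl C(=O)–O bonds (O3, O5) and all benzyl ethers, which leads to diol 15. Ring A of 15 is then taken back to a 5-oxo-7-benzyloxycyclohexene (two extra H), and C3–OH to C3=O.
- Key cut: the pyran ring O1–C2–C3–C4–C4a–C8a is contracted to the furan ring O–C3–C4–C4a–C8a of a 4-oxotetrahydrobenzofuran, with C2 outside the ring as an aryl carbinol. The furan is cut at C4–C4a and O–C3 into an epoxy-enal and 5-(benzyloxy)cyclohexane-1,3-dione.
- Enabling feature: O1 lies between C8a (ketone level once ring A is non-aromatic) and the carbinol-type C2, whose neighbour C3 is oxygenated. This is the 6-hydroxypyran-3-one pattern. Ring A (O on C5, C7, C8a) equals a cyclohexane-1,3-dione plus one sp3 C–O, so O7 (ether) and O5 (carbonyl) differ from the outset.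
- Forward order: saturated ring A, then furan, then pyranone ring C by ring expansion, then reductive locking and alkene shift, then C3 reduction, then aromatisation of ring A, then two esters, then hydrogenolysis.
- Stereochemistry: C2 comes from a catalytic asymmetric epoxidation, and its benzylic C–O bond is never broken afterwards. C3 comes from substrate-controlled hydride delivery that gives the 2,3-cis alcohol.

Key step: step 5

Assumption: the sp3 carbon bearing the future 7-O-benzyl group is a temporary stereocentre, as are C3 of the dihydrofuran ring in 8, C8a in 10 and 11, and C6 in 14. These compounds are carried as epimer mixtures, their SMILES leave such centres open, and all of them vanish by step 8. Commercial triol 4 is used as its cis/trans mixture.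

Step 1
Reactants: 1 3,4-bis(benzyloxy)benzaldehyde; 2 (triphenylphosphoranylidene)acetaldehyde
Product: 3 (E)-3-[3,4-bis(benzyloxy)phenyl]prop-2-enal
Conditions: 2 (1.0 equiv), toluene, 80 °C
Reagents that add atoms: none
Why: Wittig olefination with the stabilised formylmethylene ylide should give the (E)-enal, and the use of one equivalent of ylide limits a second homologation.

Step 2
Reactants: 4 cyclohexane-1,3,5-triol
Product: 5 5-(benzyloxy)cyclohexane-1,3-diol (isomer mixture)
Conditions: NaH (1 equiv), BnBr (0.8 equiv), DMF, 0 °C to rt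
Reagents that add atoms: benzyl bromide BrCc1ccccc1
Why: Williamson etherification with the triol in excess should stop mainly at the mono-ether, and the configuration is irrelevant because no stereocentre survives in 6.

Step 3
Reactants: 5 5-(benzyloxy)cyclohexane-1,3-diol
Product: 6 5-(benzyloxy)cyclohexane-1,3-dione
Conditions: IBX (2.4 equiv), EtOAc, 75 °C
Reagents that add atoms: none
Why: IBX oxidation of a 1,3-diol through the β-hydroxy ketone to the β-diketone runs under neutral heterogeneous conditions, and the product rests as its enol, which disfavours β-elimination of benzyl alcohol.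

Step 4
Reactants: 3 (E)-3-[3,4-bis(benzyloxy)phenyl]prop-2-enal; 6 5-(benzyloxy)cyclohexane-1,3-dione
Product: 9 6-(benzyloxy)-2-{(R)-[3,4-bis(benzyloxy)phenyl](hydroxy)methyl}-6,7-dihydro-1-benzofuran-4(5H)-one, via epoxy aldehyde 7 (not isolated), via dihydrofuranol 8 (not isolated)
Conditions: (S)-2-{bis[3,5-bis(trifluoromethyl)phenyl](trimethylsilyloxy)methyl}pyrrolidine (10 mol %), 35% aq H2O2 (1.3 equiv), CH2Cl2, rt; then 6, Et3N (20 mol %), rt; then PPTS (20 mol %), 4 Å MS, rt
Reagents that add atoms: hydrogen peroxide OO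
Why: In this iminium–enamine epoxidation followed by a one-pot Feist–Bénary furan synthesis (aldol of C2 of the dione on the CHO group, 5-exo-tet opening of the epoxide at Cα by the enol oxygen, dehydration), the (S)-catalyst shields the Re face of Cβ of the E-iminium ion, so the peroxide should add to the Si face and fix the (R) benzylic C–O bond, which stays intact while the Cα centre is lost on aromatisation.

Step 5
Reactants: 9 6-(benzyloxy)-2-{(R)-[3,4-bis(benzyloxy)phenyl](hydroxy)methyl}-6,7-dihydro-1-benzofuran-4(5H)-one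
Product: 10 (2R)-7-(benzyloxy)-2-[3,4-bis(benzyloxy)phenyl]-8a-hydroxy-6,7,8,8a-tetrahydro-2H-chromene-3,5-dione
Conditions: mCPBA (1.05 equiv), NaHCO3, CH2Cl2, 0 °C to rt
Reagents that add atoms: mCPBA O=C(OO)c1cccc(Cl)c1
Why: Achmatowicz rearrangement: the peracid, guided by a hydrogen bond to the carbinol OH, transfers oxygen to the C2=C3 bond of the furan (the C3a=C7a bond is a deactivated push–pull vinylogous ester), the epoxy-acetal opens to the (Z)-ene-dione (here a 2-alkylidenecyclohexane-1,3-dione), and the carbinol oxygen adds to the former C7a carbonyl, so that the five-membered ring O–C3–C4–C4a–C8a is replaced by the six-membered ring O1–C2–C3–C4–C4a–C8a. The closest known reaction type is the peracid- or NBS-mediated oxidative ring expansion of 2-furyl carbinols, which includes 2,5-disubstituted and acceptor-bearing furans. The ring closes by a reversible 6-exo-trig hemiketalisation, which lies on the closed side as in other 6-alkyl-6-hydroxypyranones. C2 keeps its (R) configuration because neither its C–O nor its C–H bond takes part, and the new hemiketal centre C8a is uncontrolled and is erased in step 6. The step needs chemoselectivity for the furan over the catechol diether ring, the benzyl ethers and the ketone, which the directing OH, one equivalent of oxidant at 0 °C and the bicarbonate buffer should secure. The closure raises no regiochemical question, since the two ring carbonyls of the open form are constitutionally equivalent and both lead to 10.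

Step 6
Reactants: 10 (2R)-7-(benzyloxy)-2-[3,4-bis(benzyloxy)phenyl]-8a-hydroxy-6,7,8,8a-tetrahydro-2H-chromene-3,5-dione
Product: 12 (2R)-7-(benzyloxy)-2-[3,4-bis(benzyloxy)phenyl]-4,6,7,8-tetrahydro-2H-chromene-3,5-dione, via 8a-H enedione 11 (not isolated)
Conditions: Et3SiH (5 equiv), TFA, CH2Cl2, −40 °C; aq NaHCO3; crude 11, DBU (0.1 equiv), CH2Cl2, 0 °C, short contact
Reagents that add atoms: none
Why: Kishi reduction of the hemiketal through the cyclic oxocarbenium ion locks the O1–C8a bond, and base-catalysed γ-deprotonation (C8a–H) with α-protonation (C4) then moves the alkene to C4a=C8a to give the more stable vinylogous ester, with catalytic base at low temperature sparing the less acidic C2–H.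

Step 7
Reactants: 12 (2R)-7-(benzyloxy)-2-[3,4-bis(benzyloxy)phenyl]-4,6,7,8-tetrahydro-2H-chromene-3,5-dione
Product: 13 (2R,3R)-7-(benzyloxy)-2-[3,4-bis(benzyloxy)phenyl]-3-hydroxy-2,3,4,6,7,8-hexahydro-5H-chromen-5-one
Conditions: L-Selectride (1.2 equiv), THF, −78 °C; AcOH
Reagents that add atoms: none
Why: Substrate-controlled ketone reduction, in which the bulky hydride should attack the half-chair 2-arylpyran-3-one equatorially (as it does with 2-arylchroman-3-ones) to give the axial 2,3-cis (3R) alcohol, while the vinylogous ester carbonyl is inert at −78 °C.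

Step 8
Reactants: 13 (2R,3R)-7-(benzyloxy)-2-[3,4-bis(benzyloxy)phenyl]-3-hydroxy-2,3,4,6,7,8-hexahydro-5H-chromen-5-one
Product: 15 (2R,3R)-7-(benzyloxy)-2-[3,4-bis(benzyloxy)phenyl]chromane-3,5-diol (7,3',4'-tri-O-benzyl-(−)-epicatechin), via selenide 14 (not isolated)
Conditions: LDA (2.2 equiv), THF, −78 °C; PhSeCl (1.1 equiv); AcOH; then 30% H2O2, pyridine, CH2Cl2, 0 °C
Reagents that add atoms: none
Why: Kinetic α'-deprotonation (C6) of the vinylogous ester, selenenylation anti to the benzyloxy group and selenoxide syn-elimination towards C7–H should give the 6,7-ene, whose dienone tautomerises at once to the phenol, so ring A becomes aromatic with O7 benzylated and O5 free while C2 and C3 are untouched.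

Step 9
Reactants: 15 (2R,3R)-7-(benzyloxy)-2-[3,4-bis(benzyloxy)phenyl]chromane-3,5-diol; 16 3,4,5-tris(benzyloxy)benzoic acid
Product: 17 7,3',4'-tri-O-benzyl-(−)-epicatechin 3,5-bis[3,4,5-tris(benzyloxy)benzoate]
Conditions: 16 (2.5 equiv), DCC, DMAP, CH2Cl2, rt
Reagents that add atoms: none
Why: Steglich esterification acylates the only two free hydroxyl groups (phenolic O5 and axial O3) in one operation without touching a stereocentre.

Step 10
Reactants: 17 7,3',4'-tri-O-benzyl-(−)-epicatechin 3,5-bis[3,4,5-tris(benzyloxy)benzoate]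
Product: 18 epicatechin 3,5-di-O-gallate
Conditions: H2 (1 atm), 20% Pd(OH)2/C, THF–MeOH, rt
Reagents that add atoms: none
Why: Neutral hydrogenolysis of all nine benzyl ethers is the standard last step for catechin gallates and leaves the esters, the O1–C2 bond and both stereocentres intact.

**Compound list**
1 | 3,4-bis(benzyloxy)benzaldehyde | O=Cc1ccc(OCc2ccccc2)c(OCc2ccccc2)c1 | starting material
2 | (triphenylphosphoranylidene)acetaldehyde | O=CC=P(c1ccccc1)(c1ccccc1)c1ccccc1 | starting material
3 | (E)-3-[3,4-bis(benzyloxy)phenyl]prop-2-enal | O=C/C=C/c1ccc(OCc2ccccc2)c(OCc2ccccc2)c1 | intermediate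
4 | cyclohexane-1,3,5-triol | OC1CC(O)CC(O)C1 | starting material
5 | 5-(benzyloxy)cyclohexane-1,3-diol | OC1CC(O)CC(OCc2ccccc2)C1 | intermediate
6 | 5-(benzyloxy)cyclohexane-1,3-dione | O=C1CC(=O)CC(OCc2ccccc2)C1 | intermediate
7 | (2S,3R)-3-[3,4-bis(benzyloxy)phenyl]oxirane-2-carbaldehyde | O=C[C@H]1O[C@@H]1c1ccc(OCc2ccccc2)c(OCc2ccccc2)c1 | intermediate
8 | 6-(benzyloxy)-2-{(R)-[3,4-bis(benzyloxy)phenyl](hydroxy)methyl}-3-hydroxy-3,5,6,7-tetrahydro-1-benzofuran-4(2H)-one | O[C@H](c1ccc(OCc2ccccc2)c(OCc2ccccc2)c1)[C@H]1OC2=C(C1O)C(=O)CC(OCc1ccccc1)C2 | intermediate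
9 | 6-(benzyloxy)-2-{(R)-[3,4-bis(benzyloxy)phenyl](hydroxy)methyl}-6,7-dihydro-1-benzofuran-4(5H)-one | O[C@H](c1ccc(OCc2ccccc2)c(OCc2ccccc2)c1)c1cc2c(o1)CC(OCc1ccccc1)CC2=O | intermediate
10 | (2R)-7-(benzyloxy)-2-[3,4-bis(benzyloxy)phenyl]-8a-hydroxy-6,7,8,8a-tetrahydro-2H-chromene-3,5-dione | O=C1CC(OCc3ccccc3)CC2(O)C1=CC(=O)[C@@H](c1ccc(OCc3ccccc3)c(OCc3ccccc3)c1)O2 | intermediate
11 | (2R)-7-(benzyloxy)-2-[3,4-bis(benzyloxy)phenyl]-6,7,8,8a-tetrahydro-2H-chromene-3,5-dione | O=C1CC(OCc3ccccc3)CC2C1=CC(=O)[C@@H](c1ccc(OCc3ccccc3)c(OCc3ccccc3)c1)O2 | intermediate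
12 | (2R)-7-(benzyloxy)-2-[3,4-bis(benzyloxy)phenyl]-4,6,7,8-tetrahydro-2H-chromene-3,5-dione | O=C1CC(OCc3ccccc3)CC2=C1CC(=O)[C@@H](c1ccc(OCc3ccccc3)c(OCc3ccccc3)c1)O2 | intermediate
13 | (2R,3R)-7-(benzyloxy)-2-[3,4-bis(benzyloxy)phenyl]-3-hydroxy-2,3,4,6,7,8-hexahydro-5H-chromen-5-one | O=C1CC(OCc3ccccc3)CC2=C1C[C@@H](O)[C@@H](c1ccc(OCc3ccccc3)c(OCc3ccccc3)c1)O2 | intermediate
14 | 6-(phenylselanyl) derivative of 13 | O=C1C([Se]c3ccccc3)C(OCc3ccccc3)CC2=C1C[C@@H](O)[C@@H](c1ccc(OCc3ccccc3)c(OCc3ccccc3)c1)O2 | intermediate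
15 | (2R,3R)-7-(benzyloxy)-2-[3,4-bis(benzyloxy)phenyl]chromane-3,5-diol | Oc1cc(OCc3ccccc3)cc2c1C[C@@H](O)[C@@H](c1ccc(OCc3ccccc3)c(OCc3ccccc3)c1)O2 | intermediate
16 | 3,4,5-tris(benzyloxy)benzoic acid | OC(=O)c1cc(OCc2ccccc2)c(OCc2ccccc2)c(OCc2ccccc2)c1 | starting material
17 | 7,3',4'-tri-O-benzyl-(−)-epicatechin 3,5-bis[3,4,5-tris(benzyloxy)benzoate] | O=C(Oc1cc(OCc3ccccc3)cc2c1C[C@@H](OC(=O)c1cc(OCc3ccccc3)c(OCc3ccccc3)c(OCc3ccccc3)c1)[C@@H](c1ccc(OCc3ccccc3)c(OCc3ccccc3)c1)O2)c1cc(OCc3ccccc3)c(OCc3ccccc3)c(OCc3ccccc3)c1 | intermediate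
18 | epicatechin 3,5-di-O-gallate | O=C(Oc1cc(O)cc2c1C[C@@H](OC(=O)c1cc(O)c(O)c(O)c1)[C@@H](c1ccc(O)c(O)c1)O2)c1cc(O)c(O)c(O)c1 | target

Total step count: 10. Longest linear sequence: 9 steps (steps 2 to 10, from 4).

**Steps most likely to fail**

Step 4. The electron-rich aryl epoxide may ionise at the benzylic carbon, which erodes the enantiomeric purity. It may also be opened by the enol oxygen in the 6-endo sense, or the aldehyde may take up two dione units.
The fallback sets out from 1 and 6 and returns at 9. Titanium–BINOL-catalysed addition of (trimethylsilyl)ethynylzinc to 1 would give (R)-1-[3,4-bis(benzyloxy)phenyl]-3-(trimethylsilyl)prop-2-yn-1-ol F1. K2CO3/MeOH then gives (S)-1-[3,4-bis(benzyloxy)phenyl]prop-2-yn-1-ol F2, which has the same spatial arrangement (only the descriptor changes). TBSCl/imidazole gives its tert-butyldimethylsilyl ether F3. Diazo transfer to 6 (p-ABSA, Et3N) would give 5-(benzyloxy)-2-diazocyclohexane-1,3-dione F4. Rh2(OAc)4-catalysed formal [3+2] cycloaddition of the carbenoid from F4 with F3 (fluorobenzene, reflux, slow addition of F4) builds the furan without any epoxide as the O-TBS ether of 9 F5, and TBAF/AcOH releases 9.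

Step 5. Oxygen transfer to the acceptor-substituted furan may be slow, so that the peracid begins to attack the electron-rich arenes or the product.
The fallback sets out from 9 and returns at 10. Dye-sensitised photooxygenation (O2, methylene blue, visible light, CH2Cl2, −78 °C) adds singlet oxygen across C2 and C7a of the furan in a [4+2] cycloaddition to give the bicyclic furan endoperoxide F6. Dimethyl sulfide reduces it to the same ene-dione, which closes to 10.

Step 8. The C6 enolate may expel benzyl alcohol (loss of O7), and the selenium electrophile set free may attack the newly formed phloroglucinol ring.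
The fallback sets out from 13 (with 16) and returns at 17, so it bypasses 15. Oxalyl chloride with catalytic DMF converts 16 into 3,4,5-tris(benzyloxy)benzoyl chloride F7. Double deprotonation of 13 (KHMDS, THF–DMPU, −78 °C) and O-acylation of both the alkoxide and the cross-conjugated dienolate with F7 gives the 3-O-galloyl 5-dienol gallate F8. DDQ (dioxane, rt) then removes hydride from the oxygen-stabilised C7–H and a proton from C8, which aromatises the cyclohexadiene to 17.

**Further compounds**
F1 | step 4 | (R)-1-[3,4-bis(benzyloxy)phenyl]-3-(trimethylsilyl)prop-2-yn-1-ol | O[C@H](c1ccc(OCc2ccccc2)c(OCc2ccccc2)c1)C#C[Si](C)(C)C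
F2 | step 4 | (S)-1-[3,4-bis(benzyloxy)phenyl]prop-2-yn-1-ol | O[C@H](c1ccc(OCc2ccccc2)c(OCc2ccccc2)c1)C#C
F3 | step 4 | (S)-{1-[3,4-bis(benzyloxy)phenyl]prop-2-yn-1-yloxy}(tert-butyl)dimethylsilane | CC(C)(C)[Si](C)(C)O[C@H](c1ccc(OCc2ccccc2)c(OCc2ccccc2)c1)C#C
F4 | step 4 | 5-(benzyloxy)-2-diazocyclohexane-1,3-dione | [N-]=[N+]=C1C(=O)CC(OCc2ccccc2)CC1=O
F5 | step 4 | O-TBS ether of 9 | CC(C)(C)[Si](C)(C)O[C@H](c1ccc(OCc2ccccc2)c(OCc2ccccc2)c1)c1cc2c(o1)CC(OCc1ccccc1)CC2=O
F6 | step 5 | furan endoperoxide of 9 | O[C@H](c1ccc(OCc2ccccc2)c(OCc2ccccc2)c1)C12OOC3(O1)CC(OCc4ccccc4)CC(=O)C3=C2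
F7 | step 8 | 3,4,5-tris(benzyloxy)benzoyl chloride | O=C(Cl)c1cc(OCc2ccccc2)c(OCc2ccccc2)c(OCc2ccccc2)c1
F8 | step 8 | (2R,3R)-7-(benzyloxy)-2-[3,4-bis(benzyloxy)phenyl]-3,4,7,8-tetrahydro-2H-chromene-3,5-diyl bis[3,4,5-tris(benzyloxy)benzoate] | O=C(OC1=CC(OCc3ccccc3)CC2=C1C[C@@H](OC(=O)c1cc(OCc3ccccc3)c(OCc3ccccc3)c(OCc3ccccc3)c1)[C@@H](c1ccc(OCc3ccccc3)c(OCc3ccccc3)c1)O2)c1cc(OCc3ccccc3)c(OCc3ccccc3)c(OCc3ccccc3)c1
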